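Wednesday's run at 70 °C ended, at 30.0 min, with 7% Z beside 17% D. Z per D, divided by the minutes run, comes to 0.0137 min⁻¹ there. This ageing rate treats Z as D grown old; that is my own reading, and a scatter of 1.5 percentage points permits it without proving it.

| flask | G | L | Q | temperature | remark | time |
|---|---|---|---|---|---|---|
| Saturday's | 0.050 M | 0.125 M | 1.6 mM | 55 °C | run made earlier |  |
| Wednesday's | 0.050 M | 0.062 M | 1.6 mM | 70 °C | run made earlier |  |
| Thursday's | 0.050 M | 0.25 M | 1.6 mM | 55 °C | run made earlier |  |
| delta | 0.050 M | 0.125 M (fed, over 20 min) | 1.6 mM |  | the addition at 40 °C, then warmed to 70 °C; the feed brings no volume worth counting | 30 min |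
| epsilon | 0.050 M (fed, over 20 min) | 0.125 M | 1.6 mM | 70 °C | all else is in the flask from the start; the feed brings no volume worth counting | 30 min |
| alpha | 0.050 M | 0.125 M (fed, over 20 min) | 1.6 mM | 70 °C | all else is in the flask from the start; the feed brings no volume worth counting | 30 min |
| beta | 0.050 M | 0.125 M | 1.6 mM | 70 °C | everything together at the start | 30 min |

- Saturday's (time / min: D / %, Z / %): 5.00: 2, 1; 12.0: 0, 0; 25.0: 4, 2; 40.0: 8, 1
- Wednesday's (time / min: D / %, Z / %): 2.50: 0, 0; 6.00: 1, 0; 12.0: 4, 2; 30.0: 17, 7
- Thursday's (time / min: D / %, Z / %): 15.0: 0, 0; 30.0: 7, 1; 50.0: 12, 3; 60.0: 16, 3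

(each reading ± 1.5 percentage points)

- the numbers in the tables scatter with a standard deviation of 1.5 points

- the flask with the highest share of D in D plus Z ("all alike" if they lie within 1.5 percentage points) (delta / epsilon / alpha / beta / all alike)
- share of D in D plus Z at the end, delta
- share of D in D plus Z at the end, epsilon
- share of D in D plus Z at the end, alpha
- share of D in D plus Z at the end, beta

Two things can slow the ageing rate. Thursday's run, with twice the L of Saturday's, gives 0.00313 min⁻¹ and Saturday's gives 0.00313 min⁻¹, the same, so L slows it by no visible factor. Cold does: going from 70 °C to 55 °C divides the rate by 4.39. If the further step to 40 °C costs that factor again, the rate there is 7.11 × 10⁻⁴ min⁻¹.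

The accumulated ageing is the rate times the minutes, and the share of D, the selectivity, is one over one plus that sum. Beta, 30 min hot, comes to 70.9%. Alpha is hot for the same 30 min, so this sum gives it that figure too, though the sum takes no account of D made later while alpha's L is fed over 20 min. Epsilon's G arrives on average 10.0 min late, which gives 78.5%. Delta spends 20 min at the cold rate and 10.0 min hot, which gives 86.8%.

The forecast differs from this reckoning in its spread: 77% for delta, 75% for epsilon, 73% for alpha and 75% for beta. It names delta as highest, holding that “temperature probably drives most of the loss”.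

The flasks end with delta highest: delta 84.7%, epsilon 73.2%, alpha 67.7%, beta 65.3%. The steps behind them are these.

    G + Q → Q + X (k = 0.140 L mol⁻¹ s⁻¹, Ea = 69.0 kJ mol⁻¹)
    Q + X ⇌ E (K = 11.0 L mol⁻¹, k = 3.00 L mol⁻¹ s⁻¹, Ea = 43.0 kJ mol⁻¹, ΔH = 13.0 kJ mol⁻¹)
    L + E → Q + D (k = 2.50 L mol⁻¹ s⁻¹, Ea = 68.0 kJ mol⁻¹)
    D ⇌ Z (K = 3.10, k = 6.60 × 10⁻⁴ s⁻¹, Ea = 112 kJ mol⁻¹, ΔH = 6.00 kJ mol⁻¹)
    (constants at 70 °C)

Delta held 0.279% of D at the change of temperature, at 20.0 min, and 6.76% at 30.0 min, beside 1.22% of Z. That is 0.180 Z per D, where the ageing rate over the hot minutes gives 0.137. The same rate, taken over the 8.0 min of beta read early, gives a share of 90.1%, and that neighbour stands at 89.5%.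

All runs stem from a simulated flask for substances that don't exist; noise was put on by code.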